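## The problem

Compound 17 is a 3,4-dihydro-2H-pyran (O1, C2 to C6) whose C5=C6 bond is a β-alkoxyacrylate bearing a methyl ester; C2 carries a methyl group, C3 a formyl group and C4 an acetic acid arm esterified with the primary hydroxyl of 2-(3,4-dihydroxyphenyl)ethanol. The pyran is the only ring to be built, but it holds three contiguous stereocentres, (2S,3S,4S), with methyl and formyl cis and formyl and acetate arm trans. C3 is the weak point: its hydrogen is α to the aldehyde and β to the ring oxygen, so base can epimerise it or expel O1 as a vinylogous carboxylate and open the ring; the aldehyde must therefore appear late and never meet a basic reagent. The catechol would not survive the oxidant that makes the aldehyde, and the two esters (conjugated methyl ester, saturated arylethyl ester) cannot be told apart once the formyl group is present, so each has to be installed in its final form. C2 and C3 are neighbours and can be set together in an open chain; C4 can then be set during ring closure under the control of C3. The enabling feature is that O1–C6=C5(CO2Me) is what an alkoxide forms with methyl propiolate 12, while C4 is the β-carbon of the side-chain ester: the carbanion left at C5 by the oxa-Michael addition is placed to add to a C4 enoate, so O1–C6 and C4–C5 can be made in one operation. The descriptor at C3 is S while it carries the formyl group and R while it carries an oxymethyl group; the geometry is the same throughout.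

## Retrosynthesis

**17 back to 14 (no skeletal bond cut).** The catechol is traced to its bis(tert-butyldimethylsilyl) ether 16, the aldehyde of 16 to the primary alcohol 15, and 15 to the silyl ether 14. This order keeps the aldehyde out of every step but the last two and keeps the catechol masked through the oxidation. The forward steps must cleave an alkyl silyl ether beside two aryl silyl ethers, oxidise without base, and remove the aryl silyl groups with buffered fluoride.

**14 to 11 and 12 (cut O1–C6 and C4–C5).** Both bonds belong to the β-alkoxyacrylate, and cutting them removes the ring, the conjugated ester and the C4 stereocentre at once. What remains is the open-chain hydroxy enoate 11, which has only two stereocentres, and the three-carbon ynoate 12. The neighbouring cut at O1–C2 (oxa-Michael addition of an enol to an ethylidene aldehyde) is reversible and leaves C2 and C3 to equilibrate. A cut at C3–C4 alone would need a far more elaborate precursor. The forward reaction must close the ring faster than the intermediate carbanion is protonated and must place C4 trans to the C3 substituent.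

**11 to 5 and 10 (cut the enoate C=C).** Olefin cross-metathesis joins the terminal alkene 5 to the acrylate 10. Olefination of a β-hydroxy-α-branched aldehyde would be the neighbouring choice, but that aldehyde is prone to epimerisation and elimination and would need its hydroxyl protected. Metathesis touches neither stereocentre, tolerates the free hydroxyl and brings in the whole aryl ester in one step. It must give the E enoate.

**5 to 4, then 2 and 3, then 1 (cut the C3–vinyl bond; O–Si).** The monosilyl ether 5 comes from diol 4, and 4 from opening of the trans-epoxy alcohol 2 at C2 by the vinyl Grignard reagent 3. Epoxide 2 comes from asymmetric epoxidation of the E allylic alcohol 1. A trans-epoxide opened with inversion gives exactly the relative configuration needed, hydroxyl and oxymethyl syn along the chain that ends in the vinyl group. An aldol route that reduces the acyl carbon to the oxymethyl group would have to be anti-selective with an α-vinyl enolate, while the dependable auxiliary-based aldol additions are syn-selective. An allylmetal route would need a chiral Z γ-(silyloxymethyl)allyl reagent of unproven selectivity. The forward reaction must attack C2 and not C3 of the epoxide.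

**10 to 8 and 9, then 7, then 6 (ester C–O; O–Si).** Acrylate 10 is the ester of alcohol 8 with acryloyl chloride 9. Alcohol 8 is reached from hydroxytyrosol 6 by exhaustive silylation to 7 and selective cleavage of the alkyl silyl ether. The same alkyl-over-aryl selectivity is needed again on 14, so this step rehearses it on a simple substrate.

## Roads not taken

**Alternative 1:** Claisen ring contraction. The cut is C3–C4, with the formyl group and the C5=C6 enol ether traced to a [3,3] shift of the 2-alkenyl-4H-1,3-dioxin A1. On heating, the ring enol ether and the exocyclic alkene of A1 would form C3–C4, break one acetal C–O bond, release the aldehyde and close the dihydropyran, giving the dimethyl ester A2.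
- Merits: the aldehyde arrives at the right oxidation level with no oxidant, C3 and C4 are set in one concerted, reagent-free step, and only the methyl-bearing acetal carbon has to be bought as a stereocentre. In redox economy this road is better than the chosen one, which needs a deprotection and an oxidation after ring formation.
- Weak points:
  - The acetal tether forces a boat transition state. By analysis of that transition state, the 3,4-trans product requires the E alkene with the acetate arm turned over the ring, and the 2,3-cis relationship requires the 2,4-trans acetal, whereas acetalisation under equilibrium favours the 2,4-cis isomer.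
  - The alkene of A1 sits in a pent-2-enedioate unit with acidic γ-hydrogens. Double-bond migration and E/Z scrambling on heating would erase the control of C4.
  - A2 carries two methyl esters. The arylethyl ester would have to be made by selective saponification of the saturated ester and re-esterification with 8, on a compound whose C3 aldehyde tolerates base least.
- Against the redox advantage, the chosen plan sets esters that are differentiated from the start and a precursor, 11, that is stable and made by routine reactions.

**Alternative 2:** Hetero-Diels–Alder reaction. The cut is C2–C3 and O1–C6. Acetaldehyde A4, activated by a chiral Lewis acid, would add across the 1-methoxy diene ester A3 to give the all-cis 3,6-dihydro-2H-pyran A5 with a C4=C5 double bond.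
- Merits: two cheap achiral fragments, catalyst-derived chirality, C2 and C3 set together, and the ring formed early. The enoate of A5 is then a Michael acceptor for the acetate arm at C4.
- Weak points:
  - In A3 the methoxy donor is conjugated with the ester, which lowers the diene's reactivity, and A4 is a small, unactivated, enolisable aldehyde of the kind that normally needs doubly donor-substituted dienes.
  - The cycloaddition needs the Z methoxyacrylate geometry (methoxy outside), while the stable isomer of such units is E, which cannot easily reach the s-cis conformation.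
  - Facial discrimination between methyl and hydrogen on A4 is hard.
  - After the cycloaddition, a conjugate addition at C4 (trans to C3, under substrate control), β-elimination of the C6 methoxy group to regenerate C5=C6, ester adjustment and the same three-step endgame are still needed.
- This road is more convergent at the ring-forming stage and uses no chiral starting material. The chosen plan sets against it a ring closure that installs the C4 arm, both esters and the enol ether in their final form in one step, and C2/C3 control from a reliable catalytic epoxidation.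

**Alternative 3:** Three-component organocatalytic cascade. The cuts are C4–C5, C2=C3 and O1–C2. Under a prolinol silyl ether amine catalyst, methyl formylacetate A7 would add to the enal A6 (C4–C5, C4 under catalyst control), the new aldehyde would condense with A4 (C2=C3), and the enol oxygen would close the ring by oxa-Michael addition (O1–C2), giving the bis-silyl ether A8, which is compound 16 of the present route.
- Merits: it is the shortest road by far, it mirrors the way the open secoiridoid dialdehyde closes in nature, and it delivers the aldehyde directly, one deprotection from 17. In step count it is clearly better than the chosen plan.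
- Weak points:
  - The Michael adduct of a 1,3-dicarbonyl compound and an enal normally closes at once to a six-membered lactol through the enol oxygen and the new aldehyde, which removes the aldehyde needed for the condensation with A4.
  - A4 self-condenses and competes for the catalyst, and three aldehydes are present together.
  - The methylene group of A6 is activated twice and invites dienamine formation and oligomerisation.
  - C2 and C3 would be set in a reversible oxa-Michael and enolisation manifold, so a mixture of C2 epimers is to be expected, while 17 requires the 2,3-cis isomer.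
- The chosen plan sets against the brevity of this road C2 and C3 fixed before ring closure and a ring closure that is irreversible.

Key step: step 8

Assumption: 1 is used as the geometrically pure E isomer (commercial trans-crotyl alcohol); the locants O1 and C2 to C6 used in the text are those of the dihydropyran ring of 17.

## Route

Step 1
Reactants: 1 (E)-but-2-en-1-ol
Product: 2 [(2S,3S)-3-methyloxiran-2-yl]methanol ((2S,3S)-2,3-epoxybutan-1-ol)
Conditions: Ti(OiPr)4 (5 mol %), L-(+)-diisopropyl tartrate (6 mol %), tBuOOH, 4 Å molecular sieves, CH2Cl2, −20 °C; non-aqueous work-up, distillation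
Reagents that add atoms: tert-butyl hydroperoxide, CC(C)(C)OO
Why: Sharpless asymmetric epoxidation of a primary E allylic alcohol, a standard substrate class; the L-(+)-tartrate directs oxygen to the face that gives the (2S,3S)-epoxide, and the E geometry becomes the trans relationship of the two new stereocentres. The product is small and water-soluble, hence the work-up without water.

Step 2
Reactants: 2 [(2S,3S)-3-methyloxiran-2-yl]methanol; 3 vinylmagnesium bromide
Product: 4 (2R,3S)-2-ethenylbutane-1,3-diol
Conditions: CH2=CHMgBr (3 equiv), CuI (copper monoiodide, 10 mol %), THF/Et2O, −40 → −20 °C; sat. NH4Cl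
Reagents that add atoms: none
Why: CuI-catalysed Grignard opening of a 2,3-epoxy alcohol at C2 (SN2, inversion) gives the 1,3-diol; trans-epoxide plus inversion places hydroxyl and hydroxymethyl syn along the chain that ends in the vinyl group, and the carbinol centre of 2 is untouched. The first equivalent of 3 is consumed by the hydroxyl group.

Step 3
Reactants: 4 (2R,3S)-2-ethenylbutane-1,3-diol
Product: 5 (2S,3R)-3-[(tert-butyldimethylsilyloxy)methyl]pent-4-en-2-ol
Conditions: TBSCl (1.05 equiv), imidazole, CH2Cl2, −20 → 0 °C
Reagents that add atoms: tert-butyldimethylsilyl chloride, CC(C)(C)[Si](C)(C)Cl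
Why: Silylation of a primary hydroxyl in the presence of a secondary one, by steric discrimination of the bulky silyl chloride at low temperature; no stereocentre is involved.

Step 4
Reactants: 6 hydroxytyrosol (2-(3,4-dihydroxyphenyl)ethanol)
Product: 7 1,2-bis(tert-butyldimethylsilyloxy)-4-[2-(tert-butyldimethylsilyloxy)ethyl]benzene
Conditions: TBSCl (3.5 equiv), imidazole, DMF, rt
Reagents that add atoms: tert-butyldimethylsilyl chloride, CC(C)(C)[Si](C)(C)Cl
Why: Exhaustive imidazole-promoted silylation of two phenols and one primary alcohol; all three hydroxyls are silylated because silylation of the phenols alone is not reliable.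

Step 5
Reactants: 7 1,2-bis(tert-butyldimethylsilyloxy)-4-[2-(tert-butyldimethylsilyloxy)ethyl]benzene
Product: 8 2-[3,4-bis(tert-butyldimethylsilyloxy)phenyl]ethanol
Conditions: camphorsulfonic acid (10 mol %), MeOH/CH2Cl2 (1:1), 0 °C
Reagents that add atoms: none
Why: Acid-catalysed methanolysis cleaves the alkyl silyl ether and leaves the aryl silyl ethers, whose oxygen atoms are much less basic; this is the standard way to tell the two kinds of silyl ether apart.

Step 6
Reactants: 8 2-[3,4-bis(tert-butyldimethylsilyloxy)phenyl]ethanol; 9 acryloyl chloride
Product: 10 2-[3,4-bis(tert-butyldimethylsilyloxy)phenyl]ethyl prop-2-enoate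
Conditions: Et3N, CH2Cl2, 0 °C
Reagents that add atoms: none
Why: Acylation of a primary alcohol with an acid chloride under amine base; the aryl silyl ethers are inert to these conditions.

Step 7
Reactants: 5 (2S,3R)-3-[(tert-butyldimethylsilyloxy)methyl]pent-4-en-2-ol; 10 2-[3,4-bis(tert-butyldimethylsilyloxy)phenyl]ethyl prop-2-enoate
Product: 11 2-[3,4-bis(tert-butyldimethylsilyloxy)phenyl]ethyl (2E,4R,5S)-4-[(tert-butyldimethylsilyloxy)methyl]-5-hydroxyhex-2-enoate
Conditions: second-generation Grubbs catalyst (H2IMes)(PCy3)Cl2Ru=CHPh (5 mol %), 10 (2 equiv, excess recovered), CH2Cl2, 40 °C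
Reagents that add atoms: none
Why: Olefin cross-metathesis between an allylically branched terminal alkene, which does not homodimerise, and an acrylate; E enoates result under thermodynamic control. The free secondary hydroxyl and the silyl ethers are tolerated and neither stereocentre is touched.

Step 8
Reactants: 11 2-[3,4-bis(tert-butyldimethylsilyloxy)phenyl]ethyl (2E,4R,5S)-4-[(tert-butyldimethylsilyloxy)methyl]-5-hydroxyhex-2-enoate; 12 methyl propiolate
Product: 14 methyl (2S,3R,4S)-4-(2-{2-[3,4-bis(tert-butyldimethylsilyloxy)phenyl]ethoxy}-2-oxoethyl)-3-[(tert-butyldimethylsilyloxy)methyl]-2-methyl-3,4-dihydro-2H-pyran-5-carboxylate, via vinyl anion 13 (not isolated)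
Conditions: DABCO (20 mol %), 12 (1.3 equiv, added slowly), CH2Cl2 (0.02 M), 0 °C → rt
Reagents that add atoms: none
Why: DABCO adds to 12 to give a zwitterion basic enough to deprotonate the hydroxyl of 11, and the resulting alkoxide adds to the alkyne terminus of another molecule of 12 (O1–C6) to give the allenolate-type vinyl anion 13. The nucleophilic carbon of 13 (C5) lies within reach of the enoate β-carbon and closes the dihydropyran by 6-exo-trig Michael addition (C4–C5); the ester enolate so formed takes the proton of the next molecule of 11 and carries the chain. The closest known reaction type is the amine- or phosphine-mediated oxa-Michael/Michael domino of hydroxy enoates and enones with alkynoates that gives cyclic β-alkoxyacrylates, itself an intramolecular trapping variant of the amine-catalysed addition of alcohols to propiolates. The new stereocentre C4 is set under kinetic control by C3: in the chair-like transition state the C3–H eclipses the enoate, the tether brings C5 to one face and the silyloxymethyl group lies anti to the forming bond, which gives 3,4-trans. This chair, which keeps the silyloxymethyl group and the enoate both pseudo-equatorial, with the small methyl group axial beside oxygen, leads to the 3,4-trans product, whereas the cis product requires the tether carbon to eclipse the alkene. The step needs cyclisation to outrun protonation of 13, which is why it is run dilute in an aprotic solvent with 12 kept at low concentration. The hydroxyl cannot add to its own enoate, since that would close a four-membered ring. No reagent present is basic enough to disturb C2 or C3.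

Step 9
Reactants: 14 methyl (2S,3R,4S)-4-(2-{2-[3,4-bis(tert-butyldimethylsilyloxy)phenyl]ethoxy}-2-oxoethyl)-3-[(tert-butyldimethylsilyloxy)methyl]-2-methyl-3,4-dihydro-2H-pyran-5-carboxylate
Product: 15 methyl (2S,3R,4S)-4-(2-{2-[3,4-bis(tert-butyldimethylsilyloxy)phenyl]ethoxy}-2-oxoethyl)-3-(hydroxymethyl)-2-methyl-3,4-dihydro-2H-pyran-5-carboxylate
Conditions: HF·pyridine, pyridine, THF, 0 °C
Reagents that add atoms: none
Why: Acidic fluoride cleaves primary alkyl silyl ethers much faster than aryl ones (the reverse of the order under basic fluoride); pyridine buffering and the absence of an alcohol solvent spare both esters and the enol ether, and the short contact at 0 °C limits lactonisation of the freed hydroxyl onto the side-chain ester.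

Step 10
Reactants: 15 methyl (2S,3R,4S)-4-(2-{2-[3,4-bis(tert-butyldimethylsilyloxy)phenyl]ethoxy}-2-oxoethyl)-3-(hydroxymethyl)-2-methyl-3,4-dihydro-2H-pyran-5-carboxylate
Product: 16 methyl (2S,3S,4S)-4-(2-{2-[3,4-bis(tert-butyldimethylsilyloxy)phenyl]ethoxy}-2-oxoethyl)-3-formyl-2-methyl-3,4-dihydro-2H-pyran-5-carboxylate
Conditions: Dess–Martin periodinane (1.3 equiv), CH2Cl2, 0 °C → rt; filtration through silica
Reagents that add atoms: none
Why: Dess–Martin oxidation of a primary alcohol to the aldehyde under neutral to weakly acidic conditions, so the α-stereocentre C3 is not epimerised and O1 is not eliminated; the protected catechol and the β-alkoxyacrylate are inert. The descriptor at C3 changes from R to S without a change in geometry.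

Step 11
Reactants: 16 methyl (2S,3S,4S)-4-(2-{2-[3,4-bis(tert-butyldimethylsilyloxy)phenyl]ethoxy}-2-oxoethyl)-3-formyl-2-methyl-3,4-dihydro-2H-pyran-5-carboxylate
Product: 17 methyl (2S,3S,4S)-4-{2-[2-(3,4-dihydroxyphenyl)ethoxy]-2-oxoethyl}-3-formyl-2-methyl-3,4-dihydro-2H-pyran-5-carboxylate
Conditions: Bu4NF/AcOH (1:1, 2.5 equiv), THF, 0 °C
Reagents that add atoms: none
Why: Fluoride cleavage of aryl silyl ethers is fast at 0 °C because phenoxide is a good leaving group; acetic acid buffers the fluoride and protonates the phenoxides, so the C3 aldehyde should be neither epimerised nor opened by β-elimination.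

## Compound list

1 | (E)-but-2-en-1-ol | C/C=C/CO | starting material
2 | [(2S,3S)-3-methyloxiran-2-yl]methanol | C[C@@H]1O[C@H]1CO | intermediate
3 | vinylmagnesium bromide | C=C[Mg]Br | starting material
4 | (2R,3S)-2-ethenylbutane-1,3-diol | C[C@H](O)[C@@H](CO)C=C | intermediate
5 | (2S,3R)-3-[(tert-butyldimethylsilyloxy)methyl]pent-4-en-2-ol | C[C@H](O)[C@@H](CO[Si](C)(C)C(C)(C)C)C=C | intermediate
6 | hydroxytyrosol, 2-(3,4-dihydroxyphenyl)ethanol | OCCc1ccc(O)c(O)c1 | starting material
7 | 1,2-bis(tert-butyldimethylsilyloxy)-4-[2-(tert-butyldimethylsilyloxy)ethyl]benzene | CC(C)(C)[Si](C)(C)OCCc1ccc(O[Si](C)(C)C(C)(C)C)c(O[Si](C)(C)C(C)(C)C)c1 | intermediate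
8 | 2-[3,4-bis(tert-butyldimethylsilyloxy)phenyl]ethanol | OCCc1ccc(O[Si](C)(C)C(C)(C)C)c(O[Si](C)(C)C(C)(C)C)c1 | intermediate
9 | acryloyl chloride | C=CC(Cl)=O | starting material
10 | 2-[3,4-bis(tert-butyldimethylsilyloxy)phenyl]ethyl prop-2-enoate | C=CC(=O)OCCc1ccc(O[Si](C)(C)C(C)(C)C)c(O[Si](C)(C)C(C)(C)C)c1 | intermediate
11 | 2-[3,4-bis(tert-butyldimethylsilyloxy)phenyl]ethyl (2E,4R,5S)-4-[(tert-butyldimethylsilyloxy)methyl]-5-hydroxyhex-2-enoate | C[C@H](O)[C@@H](CO[Si](C)(C)C(C)(C)C)/C=C/C(=O)OCCc1ccc(O[Si](C)(C)C(C)(C)C)c(O[Si](C)(C)C(C)(C)C)c1 | intermediate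
12 | methyl propiolate | C#CC(=O)OC | starting material
13 | vinyl anion (allenolate) from oxa-Michael addition of the alkoxide of 11 to 12 | COC(=O)[C-]=CO[C@@H](C)[C@@H](CO[Si](C)(C)C(C)(C)C)/C=C/C(=O)OCCc1ccc(O[Si](C)(C)C(C)(C)C)c(O[Si](C)(C)C(C)(C)C)c1 | intermediate
14 | methyl (2S,3R,4S)-4-(2-{2-[3,4-bis(tert-butyldimethylsilyloxy)phenyl]ethoxy}-2-oxoethyl)-3-[(tert-butyldimethylsilyloxy)methyl]-2-methyl-3,4-dihydro-2H-pyran-5-carboxylate | COC(=O)C1=CO[C@@H](C)[C@@H](CO[Si](C)(C)C(C)(C)C)[C@@H]1CC(=O)OCCc1ccc(O[Si](C)(C)C(C)(C)C)c(O[Si](C)(C)C(C)(C)C)c1 | intermediate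
15 | methyl (2S,3R,4S)-4-(2-{2-[3,4-bis(tert-butyldimethylsilyloxy)phenyl]ethoxy}-2-oxoethyl)-3-(hydroxymethyl)-2-methyl-3,4-dihydro-2H-pyran-5-carboxylate | COC(=O)C1=CO[C@@H](C)[C@@H](CO)[C@@H]1CC(=O)OCCc1ccc(O[Si](C)(C)C(C)(C)C)c(O[Si](C)(C)C(C)(C)C)c1 | intermediate
16 | methyl (2S,3S,4S)-4-(2-{2-[3,4-bis(tert-butyldimethylsilyloxy)phenyl]ethoxy}-2-oxoethyl)-3-formyl-2-methyl-3,4-dihydro-2H-pyran-5-carboxylate | COC(=O)C1=CO[C@@H](C)[C@@H](C=O)[C@@H]1CC(=O)OCCc1ccc(O[Si](C)(C)C(C)(C)C)c(O[Si](C)(C)C(C)(C)C)c1 | intermediate
17 | methyl (2S,3S,4S)-4-{2-[2-(3,4-dihydroxyphenyl)ethoxy]-2-oxoethyl}-3-formyl-2-methyl-3,4-dihydro-2H-pyran-5-carboxylate | COC(=O)C1=CO[C@@H](C)[C@@H](C=O)[C@@H]1CC(=O)OCCc1ccc(O)c(O)c1 | target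

## Step count and least certain steps

Total: 11 steps. Longest linear sequence: 8 steps (1 → 2 → 4 → 5 → 11 → 14 → 15 → 16 → 17; the branch from 6 through 7, 8 and 10 to 11 is equally long).

**Step 8 (key step).** Most likely failures:
- Proton transfer to the vinyl anion before it cyclises, which stops the domino at the open-chain adduct.
- Insufficient facial discrimination at C4, since the chair arrangement that gives trans competes with one that gives cis.
- A long-lived alkoxide could allow silyl migration from the primary to the secondary oxygen, or vinylogous retro-aldol cleavage.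

Fallback, from 11 back to 14, with the two bonds made in separate, known operations: N-methylmorpholine-catalysed addition of 11 to 12 should give the open-chain (E)-β-alkoxyacrylate F1. N-Iodosuccinimide in AcOH/CH2Cl2 followed by Et3N should give the (Z)-α-iodo-β-alkoxyacrylate F2. Bu3SnH/AIBN in benzene at 80 °C under high dilution should then close C4–C5 by 6-exo-trig cyclisation of the vinyl radical onto the enoate and deliver 14.

**Step 2.** Most likely failure: competing attack of the vinyl nucleophile at C3 of the epoxide, because the methyl group shields C3 only slightly; this erodes the yield of the 1,3-diol. The 1,2-diol regioisomer is the only one cleaved by NaIO4, which eases purification.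

Fallback, from 2 back to 4, with the regiochemistry enforced electronically: RuCl3 (catalytic)/NaIO4 oxidation of 2 should give (2R,3S)-3-methyloxirane-2-carboxylic acid F3. MeI/K2CO3 in DMF should give methyl (2R,3S)-3-methyloxirane-2-carboxylate F4. (CH2=CH)2CuLi opens such glycidic esters at the α-carbon with inversion and should give methyl (2S,3S)-2-ethenyl-3-hydroxybutanoate F5. LiAlH4 reduction of F5 gives 4.

**Step 7.** Most likely failure: slow turnover at the allylically branched alkene of 5 while the acrylate 10, which cannot be used in large excess, is lost to self-metathesis.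

Fallback, from 5 back to 11, with the ester bond made after the alkene: cross-metathesis of 5 with a large excess of acrylic acid (same catalyst, (H2IMes)(PCy3)Cl2Ru=CHPh) should give (2E,4R,5S)-4-[(tert-butyldimethylsilyloxy)methyl]-5-hydroxyhex-2-enoic acid F6. Mitsunobu esterification of F6 with 8 (PPh3, DIAD, THF, 0 °C) activates the primary alcohol 8 rather than the hindered secondary hydroxyl of F6 and should give 11.

**Step 9.** Most likely failure: lactonisation of the freed C3 hydroxymethyl group onto the C4 acetate arm with loss of the arylethyl alcohol, or partial cleavage of an aryl silyl ether during a prolonged reaction.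

Fallback, from 4 to 16, in which the free alcohol 15 is never formed: silylation of 4 with Et3SiCl/imidazole at −40 °C should give (2S,3R)-3-[(triethylsilyloxy)methyl]pent-4-en-2-ol F7. Cross-metathesis of F7 with 10 as in step 7 should give the triethylsilyl analogue of 11, F8. The domino of step 8 should give the triethylsilyl analogue of 14, F9. Direct Swern oxidation of the primary triethylsilyl ether of F9 (oxalyl chloride, DMSO, CH2Cl2, −78 → −30 °C, then Et3N at −78 °C and cold quench) should give 16.

**Step 11.** Most likely failure: epimerisation at C3 or β-elimination of O1 if the fluoride is not fully buffered, because phenoxide and fluoride are both basic enough to enolise the aldehyde.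

Fallback, from 16 back to 17, with the aldehyde masked during desilylation: HC(OMe)3/pyridinium p-toluenesulfonate in MeOH should give the dimethyl acetal F10. Bu4NF in THF at 0 °C should give the catechol acetal F11. Pyridinium p-toluenesulfonate in wet acetone hydrolyses the acetal and gives 17.

## Further compounds

F1 | step 8 | 2-[3,4-bis(tert-butyldimethylsilyloxy)phenyl]ethyl (2E,4R,5S)-4-[(tert-butyldimethylsilyloxy)methyl]-5-{[(1E)-3-methoxy-3-oxoprop-1-en-1-yl]oxy}hex-2-enoate | COC(=O)/C=C/O[C@@H](C)[C@@H](CO[Si](C)(C)C(C)(C)C)/C=C/C(=O)OCCc1ccc(O[Si](C)(C)C(C)(C)C)c(O[Si](C)(C)C(C)(C)C)c1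
F2 | step 8 | 2-[3,4-bis(tert-butyldimethylsilyloxy)phenyl]ethyl (2E,4R,5S)-4-[(tert-butyldimethylsilyloxy)methyl]-5-{[(1Z)-2-iodo-3-methoxy-3-oxoprop-1-en-1-yl]oxy}hex-2-enoate | COC(=O)/C(I)=C/O[C@@H](C)[C@@H](CO[Si](C)(C)C(C)(C)C)/C=C/C(=O)OCCc1ccc(O[Si](C)(C)C(C)(C)C)c(O[Si](C)(C)C(C)(C)C)c1
F3 | step 2 | (2R,3S)-3-methyloxirane-2-carboxylic acid | C[C@@H]1O[C@H]1C(=O)O
F4 | step 2 | methyl (2R,3S)-3-methyloxirane-2-carboxylate | C[C@@H]1O[C@H]1C(=O)OC
F5 | step 2 | methyl (2S,3S)-2-ethenyl-3-hydroxybutanoate | C[C@H](O)[C@@H](C(=O)OC)C=C
F6 | step 7 | (2E,4R,5S)-4-[(tert-butyldimethylsilyloxy)methyl]-5-hydroxyhex-2-enoic acid | C[C@H](O)[C@@H](CO[Si](C)(C)C(C)(C)C)/C=C/C(=O)O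
F7 | step 9 | (2S,3R)-3-[(triethylsilyloxy)methyl]pent-4-en-2-ol | C[C@H](O)[C@@H](CO[Si](CC)(CC)CC)C=C
F8 | step 9 | 2-[3,4-bis(tert-butyldimethylsilyloxy)phenyl]ethyl (2E,4R,5S)-5-hydroxy-4-[(triethylsilyloxy)methyl]hex-2-enoate | C[C@H](O)[C@@H](CO[Si](CC)(CC)CC)/C=C/C(=O)OCCc1ccc(O[Si](C)(C)C(C)(C)C)c(O[Si](C)(C)C(C)(C)C)c1
F9 | step 9 | methyl (2S,3R,4S)-4-(2-{2-[3,4-bis(tert-butyldimethylsilyloxy)phenyl]ethoxy}-2-oxoethyl)-2-methyl-3-[(triethylsilyloxy)methyl]-3,4-dihydro-2H-pyran-5-carboxylate | COC(=O)C1=CO[C@@H](C)[C@@H](CO[Si](CC)(CC)CC)[C@@H]1CC(=O)OCCc1ccc(O[Si](C)(C)C(C)(C)C)c(O[Si](C)(C)C(C)(C)C)c1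
F10 | step 11 | methyl (2S,3S,4S)-4-(2-{2-[3,4-bis(tert-butyldimethylsilyloxy)phenyl]ethoxy}-2-oxoethyl)-3-(dimethoxymethyl)-2-methyl-3,4-dihydro-2H-pyran-5-carboxylate | COC(=O)C1=CO[C@@H](C)[C@@H](C(OC)OC)[C@@H]1CC(=O)OCCc1ccc(O[Si](C)(C)C(C)(C)C)c(O[Si](C)(C)C(C)(C)C)c1
F11 | step 11 | methyl (2S,3S,4S)-4-{2-[2-(3,4-dihydroxyphenyl)ethoxy]-2-oxoethyl}-3-(dimethoxymethyl)-2-methyl-3,4-dihydro-2H-pyran-5-carboxylate | COC(=O)C1=CO[C@@H](C)[C@@H](C(OC)OC)[C@@H]1CC(=O)OCCc1ccc(O)c(O)c1
A1 | alternative 1 | dimethyl (2E)-2-[(2S,4S)-4-methyl-4H-1,3-dioxin-2-yl]pent-2-enedioate (2,4-trans acetal) | COC(=O)C/C=C(/C(=O)OC)[C@H]1OC=C[C@H](C)O1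
A2 | alternative 1 | methyl (2S,3S,4S)-3-formyl-4-(2-methoxy-2-oxoethyl)-2-methyl-3,4-dihydro-2H-pyran-5-carboxylate | COC(=O)C1=CO[C@@H](C)[C@@H](C=O)[C@@H]1CC(=O)OC
A3 | alternative 2 | methyl (2Z,3E)-5-(tert-butyldimethylsilyloxy)-2-(methoxymethylidene)pent-3-enoate | CO/C=C(\C(=O)OC)/C=C/CO[Si](C)(C)C(C)(C)C
A4 | alternative 2 | acetaldehyde | CC=O
A5 | alternative 2 | methyl (2S,3R,6S)-3-[(tert-butyldimethylsilyloxy)methyl]-6-methoxy-2-methyl-3,6-dihydro-2H-pyran-5-carboxylate (2,3,6-all-cis) | COC(=O)C1=C[C@H](CO[Si](C)(C)C(C)(C)C)[C@H](C)O[C@@H]1OC
A6 | alternative 3 | 2-[3,4-bis(tert-butyldimethylsilyloxy)phenyl]ethyl (3E)-5-oxopent-3-enoate | O=C/C=C/CC(=O)OCCc1ccc(O[Si](C)(C)C(C)(C)C)c(O[Si](C)(C)C(C)(C)C)c1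
A7 | alternative 3 | methyl 3-oxopropanoate (methyl formylacetate) | COC(=O)CC=O
A8 | alternative 3 | methyl (2S,3S,4S)-4-(2-{2-[3,4-bis(tert-butyldimethylsilyloxy)phenyl]ethoxy}-2-oxoethyl)-3-formyl-2-methyl-3,4-dihydro-2H-pyran-5-carboxylate (identical with 16) | COC(=O)C1=CO[C@@H](C)[C@@H](C=O)[C@@H]1CC(=O)OCCc1ccc(O[Si](C)(C)C(C)(C)C)c(O[Si](C)(C)C(C)(C)C)c1
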